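## Structural features

The target is an isoflavan quinone: a chroman (ring A fused to the pyran ring through C4a–C8a) carries at C3 a 2,3-dimethoxy-1,4-benzoquinone (ring B) through the C3–C1' bond. Ring A has four contiguous oxygens (O1 on C8a, OMe on C8, free OH on C7, OMe on C6) and one hydrogen at C5. Ring B also has four contiguous oxygens (carbonyls C2' and C5', methoxy groups on C3' and C4'). C3 is the only stereocentre (S by the sequence rules: C2 > C1' > C4 > H); it lies between two methylene groups and has no neighbouring stereocentre or heteroatom to relay from. The fragile parts are the methoxyquinone (base, nucleophiles, reductants), the electron-rich ring A phenol (oxidants) and the C3–H bond, which is γ to a quinone carbonyl and could be lost through a quinone methide tautomer under base. The real difficulty is to set this isolated stereocentre between two tetraoxygenated aryl halves and to unveil quinone and phenol last under neutral conditions. The key step exploits the pyran ring (O1, C2, C3, C4, C4a, C8a): it is the sum of the heterodiene O1=C8a–C4a=C4 of a ring A ortho-quinone methide and a two-carbon unit C2–C3 whose C3 carries ring B. In the cycloadduct C3 has one stereogenic neighbour, the acetal carbon C2, which is temporary.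

## Logic of the disconnections

**19 to 17 (through 18).** No skeletal bond is cut; the carbonyl oxygens on C2' and C5' and the C7 hydroxyl are traced back to three benzyl ethers. Quinone and free phenol would not survive the acid, hydride and palladium chemistry used earlier, while benzyl ethers do and leave under neutral hydrogenolysis. The gain is that every earlier intermediate is a plain aryl ether. The demand is that one hydrogenolysis clears three hindered benzyl ethers and that the oxidant stops at the quinone without touching the ring A phenol.

**17 to 16.** C2–H is replaced by C2–OEt; no skeletal bond is cut. The alkoxy group turns the pyran into the cyclic acetal that is the retron of an enol ether hetero-Diels–Alder reaction. The demand on the forward step is an ionic reduction through the cyclic oxocarbenium ion that neither removes the C3 proton (which would erase the stereocentre) nor opens the ring at O1–C2.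

**16 to 7 and 14 (through 15).** C3–C4 and O1–C2 are cut. This divides the molecule into two benzene fragments of similar size and makes ring, both bonds and the stereocentre in one event. The demand is threefold: a chiral acid must ionise 7 and then distinguish the faces of the carbon that becomes C3, 14 must be a single geometric isomer, and 15 must be captured faster than it alkylates other arenes.

**14 to 12 and 13.** The aryl–vinyl bond C1'–C3 is cut. A methoxymethylene Wittig olefination of the ring B aldehyde would be the obvious route, but it gives both geometric isomers, and the two could present opposite faces of the future C3 to the catalyst. A stereoretentive cross-coupling with the preformed E-alkenylboronate 13 removes that flaw. The price is an ethyl in place of a methyl on the enol ether oxygen, a spectator that leaves in step 11. The demand is a coupling under basic conditions that keeps the acid-labile enol ether intact.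

**12 to 11 to 9 to 8 (through 10).** The C1'–Br bond, the two O–benzyl bonds and the oxygen on C5' are removed in turn. The four oxygens of ring B are then reduced to a bought phenol that lacks only the para oxygen. The demand is para-selective oxidation of 8, alkylation of the air-sensitive 10 without isolation, and monobromination of 11, whose two free positions are equivalent.

**7 to 6 to 5.** After adjusting the oxidation level (alcohol from aldehyde), the C4–C4a bond is cut. The phenol oxygen that will become O1 directs the one-carbon unit to its only free ortho position, so C4 and O1 are set in the right relation without any regiochemical choice.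

**5 to 3 to 2 to 1 (through 4).** The C8a–O bond is traced to a formyl group (aryl formate rearrangement), the formyl C–C bond is cut, and the O7–benzyl bond is cut last. An oxygen cannot be placed directly on that carbon of 2, but a formyl group goes there (para to one methoxy, ortho to the other) and peracid converts it into OH. The route arrives at 1, which already holds the C6, C7 and C8 oxygens. The demand is formylation at C4 of 2 and aryl migration in the peracid step.

## Other disconnections considered

**Alternative 1:** Ring A is removed by cutting C5–C6, C4a–C8a and C8–C8a. C6, C7 and C8 come from the alkenyl(methoxy)carbene chromium complex A2 (carbene carbon becomes C6), C8a from a carbonyl ligand, and C5 and C4a from the terminal alkyne A3, which already holds C4, C3 (S), C2 and ring B.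
- Forward step: warming A2 with A3 should give, by alkyne insertion, CO insertion, electrocyclisation of the dienylketene and tautomerisation, the phenol A1 with its hydroxyl on C8a next to the side chain. Silyl ether cleavage, Mitsunobu closure of O1–C2, removal of the methoxymethyl and benzyl groups and oxidation would follow.
- In its favour: the substitution pattern of ring A is fixed by the partners, and O1 emerges as the only free phenol, already distinguished from O7. C3 would be set beforehand by auxiliary chemistry, whose outcome is more predictable than a catalytic step on a new substrate; on certainty of configuration this alternative is the better.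
- Against it: it builds, with stoichiometric chromium, a benzene ring that the chosen plan buys as 1. A2 is a trioxygenated alkenyl carbene of doubtful stability that needs several steps. The key step sets no stereocentre and closes no pyran bond. A3 needs its own asymmetric synthesis, and five steps remain after A1.
- Comparison: both plans converge on a benzyl-protected isoflavan. The mechanism is a thermal metal-template reaction without stereocontrol, against a polar acid-catalysed cycloaddition that carries the stereocontrol. In step count the alternative is roughly twice as long.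

**Alternative 2:** The quinone ring is removed. C1'–C2' forms in the key step; the bond from the alkyne to the squarate carbonyl forms earlier, when the lithium acetylide of the ethynylchroman A6 adds to dimethyl squarate A7 to give the cyclobutenone A5.
- Forward step: heating A5 should open the four-membered ring to an enynylketene, bond the ketene carbon to the alkyne carbon that carries chroman C3, and after hydrogen transfer give the quinone A4. Debenzylation would complete the synthesis.
- In its favour: the most fragile ring is made last, directly at the quinone oxidation level and with unambiguous placement of both methoxy groups. No hydroquinone protection or separate oxidation of ring B is needed; on protecting-group and redox economy of ring B this alternative is the better. A7 is a catalogue compound.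
- Against it: the whole stereochemical and heterocyclic problem is moved into A6, which needs the pyran ring and an ethynyl group on the C3 stereocentre. The likely route runs through an epimerisable chroman-3-carbaldehyde. The thermal step competes with closure to five-membered alkylidene cyclopentenediones. Hydrogenolysis of A4 would reduce the quinone as well, so a reoxidation remains.
- Comparison: the two plans are complementary in structure; the chosen key step builds pyran and C3 and buys ring B as a phenol, the alternative builds ring B and must make pyran and C3 separately. On stereochemical integrity in the key step it is the equal of the chosen plan, since C3 is a spectator there. The endgame is shorter, the whole route longer.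

**Alternative 3:** The aryl ether bond O1–C8a is cut. The precursor A9 has a symmetrical 4-hydroxy-3,5-dimethoxyphenyl ring A with hydrogen on the future C8a, and the C2 oxygen masked as an acetate.
- Forward step: anodic oxidation of the phenol in methanol should give the methoxylated dienone A10. Methoxide then cleaves the acetate, the alkoxide adds to C8a in conjugate fashion, and loss of methanol rearomatises ring A to give A8. Hydrogenolysis and oxidation follow.
- In its favour: O7 never needs a protecting group, which is better than the chosen plan. Ring A comes from a symmetrical syringyl unit without any regiochemical question, which is equal or better. The oxidant is electricity, and the endgame is equal in length.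
- Against it: C3 must again be set beforehand, and the key step makes one bond and no stereocentre. Two-electron oxidation of 4-alkyl-2,6-dimethoxyphenols can also be diverted to para capture or to a para-quinone methide by loss of a C4 proton next to C3. Ring B, a tetraalkoxybenzene, is itself oxidisable at the anode. The addition–elimination cascade on the dienone is not assured.
- Comparison: this plan inverts the polarity of ring A (electrophilic C8a), where the chosen plan uses ring A with O1 already in place as the heterodiene. It is mechanistically elegant but delivers less per step; in overall count it is longer because of the separate asymmetric construction of A9.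

Key step: step 10

Remark on the chemistry: the alkyl group on the enol ether oxygen is taken as a spectator, so ethyl replaces methyl; the E-configured boronate 13 is a catalogue reagent and the group is deleted in step 11.
Remark on the chemistry: (R)-TRIP, (R)-3,3'-bis(2,4,6-triisopropylphenyl)-1,1'-binaphthyl-2,2'-diyl hydrogen phosphate, is assumed to lead to the 3S adduct; if the sense of induction is the opposite, (S)-TRIP is used with no other change.

## Route

Step 1
Reactants: 1 2,6-dimethoxyphenol
Product: 2 2-(benzyloxy)-1,3-dimethoxybenzene
Conditions: BnBr, K2CO3, DMF, 60 °C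
Reagents that add atoms: benzyl bromide, BrCc1ccccc1
Why: Williamson ether synthesis; the phenoxide flanked by two methoxy groups should alkylate cleanly with the reactive benzylic bromide in a polar aprotic solvent.

Step 2
Reactants: 2 2-(benzyloxy)-1,3-dimethoxybenzene
Product: 3 3-(benzyloxy)-2,4-dimethoxybenzaldehyde
Conditions: POCl3, DMF, 0 → 75 °C; then ice/H2O
Reagents that add atoms: N,N-dimethylformamide, CN(C)C=O; water, O
Why: Vilsmeier–Haack formylation; in a 1,2,3-trialkoxybenzene the central alkoxy group is twisted out of conjugation, so attack should occur at C4, para to one methoxy and ortho to the other, and the benzyl ether is expected to survive.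

Step 3
Reactants: 3 3-(benzyloxy)-2,4-dimethoxybenzaldehyde
Product: 5 3-(benzyloxy)-2,4-dimethoxyphenol, via aryl formate 4 (not isolated)
Conditions: mCPBA, CH2Cl2, 0 °C → rt; aq. NaHCO3 wash; then K2CO3 (cat.), MeOH, rt
Reagents that add atoms: 3-chloroperoxybenzoic acid, OOC(=O)c1cccc(Cl)c1
Why: Dakin-type Baeyer–Villiger oxidation; the electron-rich aryl group should migrate in preference to hydrogen to give formate 4, which is methanolysed to the phenol.

Step 4
Reactants: 5 3-(benzyloxy)-2,4-dimethoxyphenol
Product: 6 4-(benzyloxy)-2-hydroxy-3,5-dimethoxybenzaldehyde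
Conditions: MgCl2, Et3N, (CH2O)n, MeCN, reflux
Reagents that add atoms: formaldehyde (as paraformaldehyde), C=O
Why: Magnesium-mediated ortho-formylation of a phenol (Casnati–Skattebøl reaction); the magnesium phenoxide delivers formaldehyde to the ortho carbon only and a second formaldehyde takes up the hydride, and since one ortho position alone is free a single regioisomer is expected.

Step 5
Reactants: 6 4-(benzyloxy)-2-hydroxy-3,5-dimethoxybenzaldehyde
Product: 7 3-(benzyloxy)-6-(hydroxymethyl)-2,4-dimethoxyphenol
Conditions: NaBH4, THF/MeOH, 0 °C; neutral work-up, used promptly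
Reagents that add atoms: none
Why: Borohydride reduction of the salicylaldehyde to the salicyl alcohol; nothing else in 6 is reducible, and the acid-sensitive product is kept neutral and cold.

Step 6
Reactants: 8 2,3-dimethoxyphenol
Product: 9 2,3-dimethoxy-1,4-benzoquinone
Conditions: ON(SO3K)2 (2.2 equiv), KH2PO4, H2O/acetone, 0 °C → rt
Reagents that add atoms: potassium nitrosodisulfonate (Fremy's salt), [K+].[K+].[O]N(S(=O)(=O)[O-])S(=O)(=O)[O-]
Why: Teuber oxidation; the phenoxyl radical should couple with a second nitrosodisulfonate radical at the free para position and collapse to the para-quinone.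

Step 7
Reactants: 9 2,3-dimethoxy-1,4-benzoquinone
Product: 11 1,4-bis(benzyloxy)-2,3-dimethoxybenzene, via hydroquinone 10 (not isolated)
Conditions: Na2S2O4, EtOAc/H2O, rt; crude 10, then BnBr, K2CO3, DMF, 50 °C (Ar)
Reagents that add atoms: benzyl bromide, BrCc1ccccc1
Why: Dithionite reduction of the quinone followed by double Williamson benzylation; the air-sensitive hydroquinone is alkylated under argon without purification.

Step 8
Reactants: 11 1,4-bis(benzyloxy)-2,3-dimethoxybenzene
Product: 12 1,4-bis(benzyloxy)-5-bromo-2,3-dimethoxybenzene
Conditions: NBS (1.0 equiv), MeCN, 0 °C → rt, dark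
Reagents that add atoms: N-bromosuccinimide, O=C1CCC(=O)N1Br
Why: Electrophilic aromatic bromination; the two free positions of the tetraalkoxybenzene are equivalent and the first bromine should deactivate the ring against a second substitution.

Step 9
Reactants: 12 1,4-bis(benzyloxy)-5-bromo-2,3-dimethoxybenzene; 13 (E)-2-(2-ethoxyvinyl)-4,4,5,5-tetramethyl-1,3,2-dioxaborolane
Product: 14 (E)-1,4-bis(benzyloxy)-5-(2-ethoxyvinyl)-2,3-dimethoxybenzene
Conditions: Pd(dppf)Cl2 (5 mol%), K3PO4, dioxane/H2O, 80 °C; chromatography on Et3N-treated silica
Reagents that add atoms: none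
Why: Suzuki–Miyaura coupling; transmetalation and reductive elimination proceed with retention of alkene geometry, so only the E enol ether is expected, and the basic medium protects the acid-labile product.

Step 10
Reactants: 7 3-(benzyloxy)-6-(hydroxymethyl)-2,4-dimethoxyphenol; 14 (E)-1,4-bis(benzyloxy)-5-(2-ethoxyvinyl)-2,3-dimethoxybenzene
Product: 16 (2R,3S)-7-(benzyloxy)-3-[2,5-bis(benzyloxy)-3,4-dimethoxyphenyl]-2-ethoxy-6,8-dimethoxychroman (2,3-trans), via ortho-quinone methide 15 (not isolated)
Conditions: (R)-TRIP (10 mol%), 5 Å MS, PhMe, 0 °C → rt, slow addition of 7 to 14 (1.2 equiv)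
Reagents that add atoms: none
Why: The phosphoric acid protonates the benzylic hydroxyl of 7, and loss of water, assisted by the para benzyloxy group on C7 and the ortho phenol, gives ortho-quinone methide 15, which stays hydrogen-bonded to the chiral phosphate through its carbonyl oxygen, the future O1. The aryl-bearing carbon of 14, its nucleophilic terminus, attacks the methide carbon C4 while the carbonyl oxygen closes onto the developing oxocarbenium carbon C2, so C3–C4 and O1–C2 form in one asynchronous inverse-electron-demand hetero-Diels–Alder event. The closest known reaction type is the chiral phosphoric acid catalysed [4+2] cycloaddition of in situ ortho-quinone methides with enol ethers, enamides and styrenes. The pyran ring closes in the [4+2] mode (heterodiene O1=C8a–C4a=C4 plus the enol ether C2=C3); should the process be stepwise, the last bond forms by 6-exo-trig capture of the oxocarbenium ion by the phenoxide. C3 is controlled by the catalyst: the binaphthyl pocket with its 2,4,6-triisopropylphenyl walls shields one face of bound 15 and admits the enol ether in one orientation, so one enantioface of the aryl-bearing carbon is alkylated. C2 is controlled by the substrate: suprafacial addition to the E alkene places ethoxy trans to aryl, and this centre is erased in step 11, so either C2 epimer is usable. Regioselectivity follows from polarity, since the methide carbon is the only electrophilic site and the carbon β to the ethoxy oxygen the only nucleophilic one; the single E geometry from step 9 and the low stationary concentration of 15 secure enantioselectivity and chemoselectivity.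

Step 11
Reactants: 16 (2R,3S)-7-(benzyloxy)-3-[2,5-bis(benzyloxy)-3,4-dimethoxyphenyl]-2-ethoxy-6,8-dimethoxychroman
Product: 17 (3S)-7-(benzyloxy)-3-[2,5-bis(benzyloxy)-3,4-dimethoxyphenyl]-6,8-dimethoxychroman
Conditions: Et3SiH (5 equiv), BF3·OEt2, CH2Cl2, −78 → −30 °C
Reagents that add atoms: none
Why: Ionic hydrogenation of a cyclic acetal; BF3 should ionise the more Lewis-basic ethoxy oxygen and excess silane should trap the cyclic oxocarbenium ion at C2 before the C3 proton can be lost, so C3 is untouched; aryl methyl and benzyl ethers are inert at this temperature.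

Step 12
Reactants: 17 (3S)-7-(benzyloxy)-3-[2,5-bis(benzyloxy)-3,4-dimethoxyphenyl]-6,8-dimethoxychroman
Product: 19 5-[(3S)-7-hydroxy-6,8-dimethoxychroman-3-yl]-2,3-dimethoxycyclohexa-2,5-diene-1,4-dione, via hydroquinone triol 18 (not isolated)
Conditions: H2 (1 atm), 10% Pd/C, EtOAc/MeOH, rt; N2 purge, then air, rt
Reagents that add atoms: none
Why: Hydrogenolysis of three aryl benzyl ethers followed by aerobic dehydrogenation of the dimethoxyhydroquinone; this hydroquinone should be oxidised far more easily than the ring A phenol, so air should stop at the quinone, and the neutral medium leaves C3 alone.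

## Compound list

1 | 2,6-dimethoxyphenol | COc1cccc(OC)c1O | starting material
2 | 2-(benzyloxy)-1,3-dimethoxybenzene | COc1cccc(OC)c1OCc1ccccc1 | intermediate
3 | 3-(benzyloxy)-2,4-dimethoxybenzaldehyde | COc1ccc(C=O)c(OC)c1OCc1ccccc1 | intermediate
4 | 3-(benzyloxy)-2,4-dimethoxyphenyl formate | COc1ccc(OC=O)c(OC)c1OCc1ccccc1 | intermediate (not isolated)
5 | 3-(benzyloxy)-2,4-dimethoxyphenol | COc1ccc(O)c(OC)c1OCc1ccccc1 | intermediate
6 | 4-(benzyloxy)-2-hydroxy-3,5-dimethoxybenzaldehyde | COc1cc(C=O)c(O)c(OC)c1OCc1ccccc1 | intermediate
7 | 3-(benzyloxy)-6-(hydroxymethyl)-2,4-dimethoxyphenol | OCc1cc(OC)c(OCc2ccccc2)c(OC)c1O | intermediate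
8 | 2,3-dimethoxyphenol | COc1cccc(O)c1OC | starting material
9 | 2,3-dimethoxy-1,4-benzoquinone | COC1=C(OC)C(=O)C=CC1=O | intermediate
10 | 2,3-dimethoxybenzene-1,4-diol | COc1c(O)ccc(O)c1OC | intermediate (not isolated)
11 | 1,4-bis(benzyloxy)-2,3-dimethoxybenzene | COc1c(OCc2ccccc2)ccc(OCc2ccccc2)c1OC | intermediate
12 | 1,4-bis(benzyloxy)-5-bromo-2,3-dimethoxybenzene | COc1c(OCc2ccccc2)cc(Br)c(OCc2ccccc2)c1OC | intermediate
13 | (E)-2-(2-ethoxyvinyl)-4,4,5,5-tetramethyl-1,3,2-dioxaborolane | CCO/C=C/B1OC(C)(C)C(C)(C)O1 | starting material
14 | (E)-1,4-bis(benzyloxy)-5-(2-ethoxyvinyl)-2,3-dimethoxybenzene | CCO/C=C/c1cc(OCc2ccccc2)c(OC)c(OC)c1OCc1ccccc1 | intermediate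
15 | 3-(benzyloxy)-2,4-dimethoxy-6-methylidenecyclohexa-2,4-dien-1-one | C=C1C=C(OC)C(OCc2ccccc2)=C(OC)C1=O | intermediate (not isolated)
16 | (2R,3S)-7-(benzyloxy)-3-[2,5-bis(benzyloxy)-3,4-dimethoxyphenyl]-2-ethoxy-6,8-dimethoxychroman | COc1c(OC)c(OCc2ccccc2)cc([C@H]2[C@H](OCC)Oc3c(OC)c(OCc4ccccc4)c(OC)cc3C2)c1OCc1ccccc1 | intermediate
17 | (3S)-7-(benzyloxy)-3-[2,5-bis(benzyloxy)-3,4-dimethoxyphenyl]-6,8-dimethoxychroman | COc1c(OC)c(OCc2ccccc2)cc([C@H]2COc3c(OC)c(OCc4ccccc4)c(OC)cc3C2)c1OCc1ccccc1 | intermediate
18 | (3S)-3-(2,5-dihydroxy-3,4-dimethoxyphenyl)-6,8-dimethoxychroman-7-ol | COc1c(OC)c(O)cc([C@H]2COc3c(OC)c(O)c(OC)cc3C2)c1O | intermediate (not isolated)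
19 | 5-[(3S)-7-hydroxy-6,8-dimethoxychroman-3-yl]-2,3-dimethoxycyclohexa-2,5-diene-1,4-dione | COC1=C(OC)C(=O)C([C@H]2COc3c(cc(OC)c(O)c3OC)C2)=CC1=O | target

## Step count and least certain steps

Total: 12 steps. Longest linear sequence: 8 steps (steps 1 to 5, then 10 to 12); the ring B branch is 4 steps (6 to 9).

**Step 10 (key step).** The likeliest failure is poor facial selectivity at C3: the enol ether has no hydrogen-bond donor to dock onto the phosphate, and the new stereocentre lies on the nucleophile, two atoms from the bound carbonyl. Other risks are slow ionisation of the primary benzylic alcohol by a weak acid, acid-mediated E/Z scrambling or hydrolysis of 14, and self-alkylation of 15 by the electron-rich arenes present. The fallback replaces catalyst control by auxiliary control; it sets out from 14 and 7 and returns at 17.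
- Enol ether 14 is hydrolysed (1 M HCl, THF) to [2,5-bis(benzyloxy)-3,4-dimethoxyphenyl]acetaldehyde F1.
- F1 is oxidised (NaClO2, NaH2PO4, 2-methylbut-2-ene) to [2,5-bis(benzyloxy)-3,4-dimethoxyphenyl]acetic acid F2.
- F2 is joined through its pivaloyl mixed anhydride to lithiated (S)-4-benzyloxazolidin-2-one to give (S)-4-benzyl-3-{[2,5-bis(benzyloxy)-3,4-dimethoxyphenyl]acetyl}oxazolidin-2-one F3.
- Separately, 7 is allylated at the phenol only (allyl bromide, K2CO3, acetone) to [2-(allyloxy)-4-(benzyloxy)-3,5-dimethoxyphenyl]methanol F4, which PBr3 converts into 2-(allyloxy)-4-(benzyloxy)-1-(bromomethyl)-3,5-dimethoxybenzene F5.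
- The sodium enolate of F3 (NaN(SiMe3)2, THF, −78 °C) is alkylated by F5 on the face away from the auxiliary benzyl group. This should give (S)-4-benzyl-3-{(2S)-3-[2-(allyloxy)-4-(benzyloxy)-3,5-dimethoxyphenyl]-2-[2,5-bis(benzyloxy)-3,4-dimethoxyphenyl]propanoyl}oxazolidin-2-one F6, whose 2S centre maps onto 3S.
- LiBH4 releases the auxiliary and gives (2S)-3-[2-(allyloxy)-4-(benzyloxy)-3,5-dimethoxyphenyl]-2-[2,5-bis(benzyloxy)-3,4-dimethoxyphenyl]propan-1-ol F7.
- Pd(PPh3)4 with morpholine removes the allyl group to give 3-(benzyloxy)-6-{(2S)-2-[2,5-bis(benzyloxy)-3,4-dimethoxyphenyl]-3-hydroxypropyl}-2,4-dimethoxyphenol F8.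
- Mitsunobu etherification (PPh3, DIAD) closes O1–C2 to 17.

**Step 11.** Two things may go wrong. Ionisation may occur at the ring oxygen instead of the ethoxy oxygen, and reduction of the acyclic oxocarbenium ion then opens the ring. Alternatively the cyclic oxocarbenium ion may lose the C3 proton to a 4H-chromene, whose ionic hydrogenation would erode the configuration. The fallback generates no cation next to C3; it sets out from 16 and returns at 17. Mild hydrolysis (AcOH/H2O/THF) gives (3S)-7-(benzyloxy)-3-[2,5-bis(benzyloxy)-3,4-dimethoxyphenyl]-6,8-dimethoxychroman-2-ol F9. Its open form is reduced at once (NaBH4, EtOH, 0 °C) to 3-(benzyloxy)-6-{(2S)-2-[2,5-bis(benzyloxy)-3,4-dimethoxyphenyl]-3-hydroxypropyl}-2,4-dimethoxyphenol F8, the compound also met in the fallback for step 10. Mitsunobu etherification (PPh3, DIAD) then gives 17.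

**Step 12.** Cleavage of the three hindered benzyl ethers may be incomplete, or the aerobic stage may stall at a quinhydrone-type mixture or spread to the ring A phenol. The fallback sets out from 17 and returns at 19 through 18 and makes no new compound. Lewis-acid dealkylation (BCl3, pentamethylbenzene as cation scavenger, CH2Cl2, −78 °C) replaces hydrogenolysis. Isolated 18 is then oxidised under argon by hydrogen transfer to 1,4-benzoquinone, an equilibrium-controlled exchange that cannot oxidise a monophenol.

**Step 2.** Acid-induced loss of the benzyl group at 75 °C or partial formylation at the wrong carbon may occur. The fallback sets out from 2 and returns at 5, bypassing 3 and 4. NBS in MeCN gives 3-(benzyloxy)-1-bromo-2,4-dimethoxybenzene F10. Bromine–lithium exchange (n-BuLi, THF, −78 °C), borylation with B(OMe)3 and oxidation of the crude boronate (H2O2, NaOH) then give 5.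

## Further compounds

F1 | step 10 | [2,5-bis(benzyloxy)-3,4-dimethoxyphenyl]acetaldehyde | O=CCc1cc(OCc2ccccc2)c(OC)c(OC)c1OCc1ccccc1
F2 | step 10 | [2,5-bis(benzyloxy)-3,4-dimethoxyphenyl]acetic acid | OC(=O)Cc1cc(OCc2ccccc2)c(OC)c(OC)c1OCc1ccccc1
F3 | step 10 | (S)-4-benzyl-3-{[2,5-bis(benzyloxy)-3,4-dimethoxyphenyl]acetyl}oxazolidin-2-one | O=C(Cc1cc(OCc2ccccc2)c(OC)c(OC)c1OCc1ccccc1)N1[C@@H](Cc2ccccc2)COC1=O
F4 | step 10 | [2-(allyloxy)-4-(benzyloxy)-3,5-dimethoxyphenyl]methanol | OCc1cc(OC)c(OCc2ccccc2)c(OC)c1OCC=C
F5 | step 10 | 2-(allyloxy)-4-(benzyloxy)-1-(bromomethyl)-3,5-dimethoxybenzene | BrCc1cc(OC)c(OCc2ccccc2)c(OC)c1OCC=C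
F6 | step 10 | (S)-4-benzyl-3-{(2S)-3-[2-(allyloxy)-4-(benzyloxy)-3,5-dimethoxyphenyl]-2-[2,5-bis(benzyloxy)-3,4-dimethoxyphenyl]propanoyl}oxazolidin-2-one | O=C([C@@H](Cc1cc(OC)c(OCc2ccccc2)c(OC)c1OCC=C)c1cc(OCc2ccccc2)c(OC)c(OC)c1OCc1ccccc1)N1[C@@H](Cc2ccccc2)COC1=O
F7 | step 10 | (2S)-3-[2-(allyloxy)-4-(benzyloxy)-3,5-dimethoxyphenyl]-2-[2,5-bis(benzyloxy)-3,4-dimethoxyphenyl]propan-1-ol | OC[C@@H](Cc1cc(OC)c(OCc2ccccc2)c(OC)c1OCC=C)c1cc(OCc2ccccc2)c(OC)c(OC)c1OCc1ccccc1
F8 | step 10 | 3-(benzyloxy)-6-{(2S)-2-[2,5-bis(benzyloxy)-3,4-dimethoxyphenyl]-3-hydroxypropyl}-2,4-dimethoxyphenol | OC[C@@H](Cc1cc(OC)c(OCc2ccccc2)c(OC)c1O)c1cc(OCc2ccccc2)c(OC)c(OC)c1OCc1ccccc1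
F9 | step 11 | (3S)-7-(benzyloxy)-3-[2,5-bis(benzyloxy)-3,4-dimethoxyphenyl]-6,8-dimethoxychroman-2-ol | COc1c(OC)c(OCc2ccccc2)cc([C@H]2C(O)Oc3c(OC)c(OCc4ccccc4)c(OC)cc3C2)c1OCc1ccccc1
F0 | step 12 | none | none
F10 | step 2 | 3-(benzyloxy)-1-bromo-2,4-dimethoxybenzene | COc1ccc(Br)c(OC)c1OCc1ccccc1
A1 | alternative 1 | 2-{(2S)-2-[2,5-bis(benzyloxy)-3,4-dimethoxyphenyl]-3-(tert-butyldimethylsilyloxy)propyl}-4,6-dimethoxy-5-(methoxymethoxy)phenol | COc1c(OC)c(OCc2ccccc2)cc([C@H](Cc3cc(OC)c(OCOC)c(OC)c3O)CO[Si](C)(C)C(C)(C)C)c1OCc1ccccc1
A2 | alternative 1 | pentacarbonyl[1,3-dimethoxy-2-(methoxymethoxy)prop-2-en-1-ylidene]chromium | COC=C(OCOC)C(OC)=[Cr](=C=O)(=C=O)(=C=O)(=C=O)=C=O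
A3 | alternative 1 | tert-butyl({(2S)-2-[2,5-bis(benzyloxy)-3,4-dimethoxyphenyl]pent-4-yn-1-yl}oxy)dimethylsilane | C#CC[C@H](CO[Si](C)(C)C(C)(C)C)c1cc(OCc2ccccc2)c(OC)c(OC)c1OCc1ccccc1
A4 | alternative 2 | 5-[(3S)-7-(benzyloxy)-6,8-dimethoxychroman-3-yl]-2,3-dimethoxycyclohexa-2,5-diene-1,4-dione | COC1=C(OC)C(=O)C([C@H]2COc3c(cc(OC)c(OCc4ccccc4)c3OC)C2)=CC1=O
A5 | alternative 2 | 4-{[(3S)-7-(benzyloxy)-6,8-dimethoxychroman-3-yl]ethynyl}-4-hydroxy-2,3-dimethoxycyclobut-2-en-1-one | COC1=C(OC)C(O)(C#C[C@H]2COc3c(cc(OC)c(OCc4ccccc4)c3OC)C2)C1=O
A6 | alternative 2 | (3S)-7-(benzyloxy)-3-ethynyl-6,8-dimethoxychroman | C#C[C@H]1COc2c(cc(OC)c(OCc3ccccc3)c2OC)C1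
A7 | alternative 2 | 3,4-dimethoxycyclobut-3-ene-1,2-dione (dimethyl squarate) | COC1=C(OC)C(=O)C1=O
A8 | alternative 3 | (3S)-3-[2,5-bis(benzyloxy)-3,4-dimethoxyphenyl]-6,8-dimethoxychroman-7-ol | COc1c(OC)c(OCc2ccccc2)cc([C@H]2COc3c(cc(OC)c(O)c3OC)C2)c1OCc1ccccc1
A9 | alternative 3 | (2S)-2-[2,5-bis(benzyloxy)-3,4-dimethoxyphenyl]-3-(4-hydroxy-3,5-dimethoxyphenyl)propyl acetate | CC(=O)OC[C@@H](Cc1cc(OC)c(O)c(OC)c1)c1cc(OCc2ccccc2)c(OC)c(OC)c1OCc1ccccc1
A10 | alternative 3 | (2S)-2-[2,5-bis(benzyloxy)-3,4-dimethoxyphenyl]-3-(3,3,5-trimethoxy-4-oxocyclohexa-1,5-dien-1-yl)propyl acetate | CC(=O)OC[C@@H](CC1=CC(OC)(OC)C(=O)C(OC)=C1)c1cc(OCc2ccccc2)c(OC)c(OC)c1OCc1ccccc1
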